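The data are calculated with constants of no real substance, and the scatter is random.

Late in the two earlier runs the target, crystals counted in it, was still climbing, and the bench habit is to extend that climb as a straight line; the flask's charge lies at the geometric mean of theirs, so I read across between them.

| flask | starting material | remark | time |
|---|---|---|---|
| south-west | 0.10 M | run made earlier |  |
| south | 0.40 M | run made earlier |  |
| flask | 0.20 M |  | 1.0 h |

- south-west (time / min: target / %, crystals / %, starting material / %): 4.00: 1.5, 0, 91.7; 8.00: 2.1, 0, 81.2; 15.0: 2.2, 0, 71.8; 25.0: 5.0, 0, 61.2; 50.0: 11.0, 0.4, 43.0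
- south (time / min: target / %, crystals / %, starting material / %): 10.0: 2.2, 0, 70.8; 20.0: 0.6, 0.9, 56.7; 30.0: 3.3, 1.9, 44.6; 40.0: 8.0, 0.9, 36.7; 50.0: 7.1, 4.6, 31.7

(scatter of a reading: 1 percentage point)

- what is said of target includes crystals
- crystals is a solid; its amount is given per volume of the solution
- the analysis behind the earlier runs scatters by 1 percentage point, standard deviation

- the target and crystals together standing at 1.0 h, as a percentage of the starting material charged
- concentration of target in solution at 1.0 h, in percent of saturation

At 50.0 min the runs stood at 11.0% and 7.1%, whose geometric mean gave me Ym = 8.84% as my estimate for the flask at that time, built from readings that each scatter by 1 percentage point. Their late slopes, 0.144 h⁻¹ and 0.114 h⁻¹ as fractions of the charge, average g = 0.129 h⁻¹, while starting material fell with apparent first-order constants of 0.847 h⁻¹ and 1.02 h⁻¹, averaging k = 0.936 h⁻¹. I took the line as usable while the time Δt past that reading stays short of the reciprocal of k, 64.1 min, and for the flask the ratio kΔt was 0.156, so I expected a slight bend. Letting the gain fall in step with starting material and integrating, I had Y = Ym + C(1 − exp(−kΔt)), where C = g/k = 13.8% is the reach, the gain my reckoning still allowed after that reading, and this gave 10.8%.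

The forecast, expecting that “an intermediate probably builds up, giving a lag”, stood at 15% and 115%, higher on yield than my figure, and the flask gave 11.4% and 114%.

    starting material ⇌ intermediate (K = 0.960, k = 3.50 × 10⁻⁴ s⁻¹)
    intermediate → side product A (k = 9.60 × 10⁻⁵ s⁻¹)
    intermediate → target (k = 1.80 × 10⁻⁴ s⁻¹)
    crystals ⇌ target, rate k4*(cs4 - [target]) while solid is left; crystals form when [target] > cs4 (solubility = 14.0 mM, k = 0.00350 s⁻¹)
    2 starting material → homo dimer (k = 3.80 × 10⁻⁴ M⁻¹ s⁻¹)
    starting material + target → side product B (k = 0.00140 M⁻¹ s⁻¹)

With the reach, my figure lay 0.60 points below this flask. The same flask left until 4.0 h lies well past the border, with kΔt = 2.96, and there the reach gave 21.9%. That flask stood at 30.7%, higher than the reckoning, with 7.47% of the starting material left and 23.5% as crystals.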